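Remark on the chemistry: the geometry of the vinyl ether is lost when ring C aromatises, so the ring-expansion precursor is built as the Z isomer 16 (same skeleton, same bond formed, same product 19 as the E isomer F10), which avoids an (E)-2-aryloxyvinyllithium whose lithium and aryloxide are anti and set up for elimination. The atom mapping of 16 onto 19 (carbonyl carbon to C6–OH, the three methoxy carbons to C5, C4, C3, the vinyl carbons to C2–H and C1–O–B) is consistent, so no structure needs correcting.

## Structural features

- The target 28 is a linear hexamer of six benzene rings A to F joined only by five diaryl ether oxygens. It carries fifteen free phenolic hydroxyls and has no stereocentre, so no stereocentres stand next to each other and none has to be set.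
- Ring A is a 2,4,6-trihydroxyphenoxy cap, rings B, D and E are 3,5-dihydroxy rings oxygenated at C1 and C4, and ring F is a 3,4,5-trihydroxyphenoxy cap.
- Each ether joins a carbon flanked by two oxygen-bearing carbons (A C1, B C4, C C6, D C4, E C4) to a carbon with a free ortho position on the next ring (B C1, C C1, D C1, E C1, F C1).
- Ring C is the exception: five contiguous oxygens (hydroxyls at C3, C4, C5; aryloxy groups at C6 to ring D and at C1 to ring B) and a single hydrogen at C2.
- The free polyphenol, above all the pyrogallol-type rings C and F, is oxidised by air, fastest as a phenoxide. On the way, the ynol ether, the enol ether with its allylic tertiary methyl ether (acid-labile) and the cyclobutenone (heat-labile) are the sensitive groups.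
- The real difficulty is ring C: its five oxygens must be told apart so that only O–C6 is free for ring D, next to the already hindered O–B ether at C1.
- The key step uses the fact that C3, C4, C5 and C6 with their oxygens are the four carbons of a squarate, and that C1 (with O–B) and C2 (with H) are a 2-aryloxyvinyl group. Closing C6–C1 therefore builds ring C with every oxygen in place.

## Logic of the disconnections

**28 to 26.** Fifteen O–CH3 bonds are cut. Methyl is the one protecting group that survives butyllithium, hot xylene and copper with base, and 11 already delivers two of them. The gain is a single robust, chromatographable precursor. The demand is one exhaustive Lewis-acid dealkylation that leaves the five diaryl ethers alone.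

**26 to 19 + 25.** The ring D C1–O bond is cut, the oxygen staying on ring C C6. This splits the hexamer near its middle into two trimers and puts the halide on the unflanked carbon. The demand is a copper coupling of a phenol with two ortho substituents and an electron-rich bromide.

**19 to 16 (key).** The ring C C6–C1 bond is cut, which unravels the arene to 17, and C6 is reconnected to C3 to give the four-membered ring. A pentaoxygenated benzene is thereby reduced to a cyclobutenone with a vinyl ether arm, and the only free hydroxyl is the one ring D needs. The demand is outward rotation of the methoxy group on ring opening and a ketene that closes before it is intercepted.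

**16 to 15.** The Z alkene is traced back to the alkyne. This removes any need for a 2-aryloxyvinyl metal. The demand is a syn semihydrogenation that stops at the alkene.

**15 to 10 + 11.** The bond between the quaternary ring carbon (future C3) and the alkyne carbon (future C2) is cut, together with the O–CH3 on that quaternary carbon. Because 11 is symmetric there is no regiochemistry to control. The demand is clean monoaddition of 13 and O-methylation of 14 in the same flask.

**10 to 7 + 8.** The O–C(vinyl) bond (future C1–O) is cut. The two carbons C1 and C2 then come from a commodity chloroalkene. The demand is that the hindered phenoxide of 7 adds to 9.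

**7 to 3 + 5, then 3 to 1 and 5 to 4.** The ring B C1–O bond is cut with the oxygen on ring A, so the hindered partner is the nucleophile and the bromide is unflanked. The benzyl group of 5 keeps the ring B C4 oxygen from self-coupling. 3 comes from 1 by exchange of the formyl carbon for oxygen, and 5 from 4 by O-alkylation.

**25 to 4 + 24, 24 to 21, 21 to 4 + 20.** The ring E C1–O and ring F C1–O bonds are cut as oxidative boron couplings. The bromide of 4 survives each coupling and becomes the next handle, so 4 serves as rings B, D and E. The demand is chemoselectivity for boron over bromine with a di-ortho-methoxy phenol.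

## Other disconnections considered

Alternative 1: The cut removes both ether bonds of ring B at once (B C1–O to ring A and B C4–O to ring C), with ring B as a doubly electrophilic arene.
- Forward step: the cationic cyclopentadienyl complex of divalent ruthenium with 2,5-dichloro-1,3-dimethoxybenzene, A1, would take the phenoxide of 3 at the chloride with two free ortho positions. In the same flask the phenoxide of the ring C phenol A2 would then displace the chloride flanked by two methoxy groups, giving the complexed trimer A3. Photolytic arene release in MeCN and hydrogenolysis would lead to 19.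
- In favour: addition–elimination on a cationic η6-arene is fast even for an electron-rich ring. Three rings are joined in one pot, the most hindered ether (B C4–O–C) needs no copper coupling, and no intermediate is thermally or acid-labile. On convergence and on robustness of intermediates it is the better plan.
- Against: the pentaoxygenated ring is not made but only moved into A2, whose five oxygens still have to be differentiated in a sequence of its own. The order of the two substitutions rests only on a steric rate difference between the two chlorides, and crossover would give ring-exchanged or symmetric ethers. The second substitution puts a hindered phenoxide on a doubly flanked carbon. Ruthenium is used stoichiometrically and a photochemical step is needed.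
- Comparison: from the dimer level to 19 the step count is about equal (complexation, double substitution, arene release, debenzylation against steps 5 to 8), but it is longer once A2 is counted. The chosen plan fixes regiochemistry by connectivity, where this one relies on selectivity.

Alternative 2: The cut falls on two C–C bonds of ring B, C2–C3 and C6–C1 in ring B numbering (C1–C2 and C5–C6 in the numbering of the benzoate).
- Forward step: [4+2] cycloaddition of the 2-aryloxy-1-methoxy-1,3-bis(trimethylsilyloxy)diene A4, which carries ring C on oxygen, with the ynoate A5, which carries ring A on oxygen. Loss of methanol would give the resorcinol ester A6.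
- In favour: the hardest ether of the trimer, B C4–O–C, would be made by plain O-alkylation of A2 with an α-halo-β-keto ester before ring B exists, without metal. On that bond it is the better plan. Ring B also arrives with free hydroxyls, which could spare two methyl ether cleavages at the end.
- Against: A2 is needed here too, so ring C stays unsolved. A5 is a push–pull alkyne whose oxygen donor on the β-carbon weakens it as a dienophile and works against the polarisation that the regiochemistry depends on. A6 carries an ester at B C2 that the target lacks, so hydrolysis and decarboxylation, protection of two hydroxyls and debenzylation must follow.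
- Comparison: both plans are pericyclic ring constructions in which the substitution pattern follows from connectivity, and in that respect they are equal. This one builds the easy, symmetric ring and costs at least three more steps after its key step.

Alternative 3: The cut falls on two C–C bonds of ring A (A C2–C3 and A C5–C6), so ring A is grown last.
- Forward step: the bis-enolate of dimethyl 3-oxopentanedioate A7 would be acylated twice by the two ester groups of the aryloxymalonate A8, which carries the whole BCDEF chain. Ring A would close as the phloroglucinol diester A9, and the two esters would then be removed by hydrolysis and decarboxylation.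
- In favour: the A–O–B ether at a doubly flanked carbon would come from O-alkylation of a phenol with a halomalonate, not from a diaryl ether coupling. Ring A would emerge with free hydroxyls, three fewer methyl ethers to cleave. It needs no metal and only cheap reagents. On these points it is the equal or the better.
- Against: it addresses the least demanding ring and needs the full pentamer, ring C included, first. The ring-forming step comes last on the most valuable intermediate. A8 is a very hindered malonate, so retro-Claisen and transesterification pathways would compete with the double acylation. Two esters must be removed in the presence of an air-sensitive free phloroglucinol, and the other twelve methyl ethers still need BBr3.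
- Comparison: less convergent (5 + 1 against 3 + 3) and longer by the ester removals. Mechanistically it is sound carbonyl chemistry, but it does not touch the real problem.

Key step: step 8

## Route

Step 1
Reactants: 1 2,4,6-trimethoxybenzaldehyde
Product: 3 2,4,6-trimethoxyphenol, via aryl formate 2 (not isolated)
Conditions: mCPBA, CH2Cl2, 0 °C → rt; then K2CO3 (cat.), MeOH, rt
Reagents that add atoms: mCPBA (3-chloroperoxybenzoic acid) OOC(=O)c1cccc(Cl)c1
Why: Baeyer–Villiger (Dakin-type) oxidation: the very electron-rich aryl group migrates to oxygen to give formate 2, and methanolysis frees the phenol.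

Step 2
Reactants: 4 4-bromo-2,6-dimethoxyphenol
Product: 5 2-(benzyloxy)-5-bromo-1,3-dimethoxybenzene
Conditions: BnBr, K2CO3, DMF, rt
Reagents that add atoms: benzyl bromide BrCc1ccccc1
Why: Williamson ether synthesis; the benzyl group stops the bromophenol from coupling with itself in step 3 and is later removed by hydrogenolysis without touching methyl ethers.

Step 3
Reactants: 3 2,4,6-trimethoxyphenol; 5 2-(benzyloxy)-5-bromo-1,3-dimethoxybenzene
Product: 6 2-(benzyloxy)-1,3-dimethoxy-5-(2,4,6-trimethoxyphenoxy)benzene
Conditions: CuI (10 mol %), picolinic acid (20 mol %), K3PO4, DMSO, 90 °C, argon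
Reagents that add atoms: none
Why: Ullmann diaryl ether synthesis with the hindered partner as phenoxide and the bromide on a carbon with two free ortho positions, the arrangement that picolinate-ligated copper handles best.

Step 4
Reactants: 6 2-(benzyloxy)-1,3-dimethoxy-5-(2,4,6-trimethoxyphenoxy)benzene
Product: 7 2,6-dimethoxy-4-(2,4,6-trimethoxyphenoxy)phenol
Conditions: H2 (1 atm), Pd/C, EtOAc–MeOH, rt
Reagents that add atoms: none
Why: Hydrogenolysis of the benzyl aryl ether; diaryl ethers and methyl ethers are inert under these conditions.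

Step 5
Reactants: 7 2,6-dimethoxy-4-(2,4,6-trimethoxyphenoxy)phenol; 8 trichloroethene
Product: 10 2-{[(E)-1,2-dichloroethenyl]oxy}-1,3-dimethoxy-5-(2,4,6-trimethoxyphenoxy)benzene, via dichloroacetylene 9 (not isolated)
Conditions: K2CO3, DMF, 70 °C
Reagents that add atoms: none
Why: Base eliminates HCl from 8 to give 9 in low concentration, and the phenoxide adds to it in anti fashion, which sets the E geometry of the dichlorovinyl ether; this is the standard entry to aryl ynol ethers.

Step 6
Reactants: 10 2-{[(E)-1,2-dichloroethenyl]oxy}-1,3-dimethoxy-5-(2,4,6-trimethoxyphenoxy)benzene; 11 dimethyl squarate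
Product: 15 racemic 4-{[2,6-dimethoxy-4-(2,4,6-trimethoxyphenoxy)phenoxy]ethynyl}-2,3,4-trimethoxycyclobut-2-en-1-one, via chloroethynyl ether 12 (not isolated), via lithium acetylide 13 (not isolated), via lithium alkoxide 14 (not isolated)
Conditions: n-BuLi (2.05 equiv), THF, −78 → −40 °C; cannulated into 11, THF, −78 °C; MeOTf, −78 → 0 °C
Reagents that add atoms: methyl trifluoromethanesulfonate COS(=O)(=O)C(F)(F)F
Why: n-BuLi dehydrochlorinates 10 to 12 and exchanges its chlorine to give acetylide 13, a configurationally trivial nucleophile that cannot eliminate; 1,2-addition to one carbonyl of symmetric 11 and O-methylation of the tertiary alkoxide by the triflate are standard squarate chemistry. The new quaternary centre forms as a racemate and disappears in step 8.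

Step 7
Reactants: 15 racemic 4-{[2,6-dimethoxy-4-(2,4,6-trimethoxyphenoxy)phenoxy]ethynyl}-2,3,4-trimethoxycyclobut-2-en-1-one
Product: 16 racemic 4-{(Z)-2-[2,6-dimethoxy-4-(2,4,6-trimethoxyphenoxy)phenoxy]ethenyl}-2,3,4-trimethoxycyclobut-2-en-1-one
Conditions: H2 (1 atm), Pd/CaCO3 poisoned with Pb(OAc)2, quinoline, EtOAc, rt
Reagents that add atoms: none
Why: Lindlar semihydrogenation delivers H2 syn and so gives the Z enol ether, as in the reduction of alkoxyethynyl carbinols in the Arens–van Dorp synthesis; the tetrasubstituted dialkoxy enone double bond is not reduced. The acid-labile product is passed through Et3N-deactivated silica and used at once.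

Step 8
Reactants: 16 racemic 4-{(Z)-2-[2,6-dimethoxy-4-(2,4,6-trimethoxyphenoxy)phenoxy]ethenyl}-2,3,4-trimethoxycyclobut-2-en-1-one
Product: 19 6-[2,6-dimethoxy-4-(2,4,6-trimethoxyphenoxy)phenoxy]-2,3,4-trimethoxyphenol, via dienylketene 17 (not isolated), via cyclohexadienone 18 (not isolated)
Conditions: p-xylene (0.01 M, degassed), 138 °C, argon
Reagents that add atoms: none
Why: Heating opens the cyclobutenone by a four-electron conrotatory electrocyclic reaction that breaks the bond between the carbonyl carbon and the quaternary carbon and gives dienylketene 17. The methoxy donor on the breaking bond rotates outward, so the aryloxyvinyl arm turns inward and ends cis to the ketene; this torquoselectivity is the one selectivity the step needs, and the oxygen substituent secures it. A six-electron disrotatory electrocyclisation between the ketene carbon (ring C C6) and the aryloxy-bearing vinyl carbon (C1) then closes the six-membered ring as 2,4-cyclohexadienone 18. Enolisation of the C1 hydrogen aromatises 18 to phenol 19, which erases both the transient sp3 centre and the Z geometry, so no stereocentre needs control. The closest known reaction is the Moore rearrangement of squarate-derived 4-alkenyl-4-alkoxycyclobutenones to hydroquinone monoethers. An inward substituent on the alkene terminus is tolerated because the partner is the unhindered sp carbon of the ketene, as in the ready closure of dienylketenes with disubstituted termini. The substituent order follows from connectivity: the squarate carbons become C3 to C6, and the only unprotected oxygen is the former carbonyl at C6. High dilution and exclusion of water and alcohols keep the ketene from being intercepted.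

Step 9
Reactants: 4 4-bromo-2,6-dimethoxyphenol; 20 (3,4,5-trimethoxyphenyl)boronic acid
Product: 21 5-bromo-1,3-dimethoxy-2-(3,4,5-trimethoxyphenoxy)benzene
Conditions: Cu(OAc)2 (1 equiv, turned over by air), pyridine, 4 Å MS, CH2Cl2, dry air, rt
Reagents that add atoms: none
Why: Chan–Lam coupling arylates the phenol oxidatively at room temperature and leaves the C–Br bond untouched, so the bromide of 4 is kept as the next handle.

Step 10
Reactants: 21 5-bromo-1,3-dimethoxy-2-(3,4,5-trimethoxyphenoxy)benzene
Product: 24 [3,5-dimethoxy-4-(3,4,5-trimethoxyphenoxy)phenyl]boronic acid, via aryllithium 22 (not isolated), via lithium borate 23 (not isolated)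
Conditions: n-BuLi, THF, −78 °C; B(OiPr)3, −78 °C → rt; 1 M HCl
Reagents that add atoms: triisopropyl borate CC(C)OB(OC(C)C)OC(C)C; water O
Why: Bromine–lithium exchange at −78 °C is faster than any ortho-metalation of the methoxy arenes; borylation of the aryllithium and hydrolysis of the borate give the boronic acid.

Step 11
Reactants: 4 4-bromo-2,6-dimethoxyphenol; 24 [3,5-dimethoxy-4-(3,4,5-trimethoxyphenoxy)phenyl]boronic acid
Product: 25 5-bromo-2-[2,6-dimethoxy-4-(3,4,5-trimethoxyphenoxy)phenoxy]-1,3-dimethoxybenzene
Conditions: Cu(OAc)2 (1 equiv, turned over by air), pyridine, 4 Å MS, CH2Cl2, dry air, rt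
Reagents that add atoms: none
Why: A second Chan–Lam coupling of the same bromophenol, with the boron on a carbon that has two free ortho positions; the bromide survives again and becomes the electrophilic site of the DEF trimer.

Step 12
Reactants: 19 6-[2,6-dimethoxy-4-(2,4,6-trimethoxyphenoxy)phenoxy]-2,3,4-trimethoxyphenol; 25 5-bromo-2-[2,6-dimethoxy-4-(3,4,5-trimethoxyphenoxy)phenoxy]-1,3-dimethoxybenzene
Product: 26 1-[2,6-dimethoxy-4-(2,4,6-trimethoxyphenoxy)phenoxy]-2-{3,5-dimethoxy-4-[3,5-dimethoxy-4-(3,4,5-trimethoxyphenoxy)phenoxy]phenoxy}-3,4,5-trimethoxybenzene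
Conditions: CuI (20 mol %), picolinic acid (40 mol %), K3PO4, DMSO, 100 °C, argon
Reagents that add atoms: none
Why: Ullmann diaryl ether synthesis joining the two trimers; the hindered component is again the phenoxide and the bromide sits on an unflanked carbon, as in step 3.

Step 13
Reactants: 26 1-[2,6-dimethoxy-4-(2,4,6-trimethoxyphenoxy)phenoxy]-2-{3,5-dimethoxy-4-[3,5-dimethoxy-4-(3,4,5-trimethoxyphenoxy)phenoxy]phenoxy}-3,4,5-trimethoxybenzene
Product: 28 4-{3,5-dihydroxy-4-[3,5-dihydroxy-4-(3,4,5-trihydroxyphenoxy)phenoxy]phenoxy}-5-[2,6-dihydroxy-4-(2,4,6-trihydroxyphenoxy)phenoxy]benzene-1,2,3-triol, via aryloxydibromoborane 27 (not isolated)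
Conditions: BBr3 (3 equiv per OMe), CH2Cl2, −78 °C → rt; then H2O, 0 °C, argon
Reagents that add atoms: none
Why: Lewis-acid dealkylation: each methyl ether is activated on boron and loses bromomethane by bromide attack at the methyl carbon, while the sp2 C–O bonds of the five diaryl ethers are not attacked. Hydrolysis of the B–O bonds frees the fifteen phenols under acidic, oxygen-free conditions.

## Compound list

1 | 2,4,6-trimethoxybenzaldehyde | COc1cc(OC)c(C=O)c(OC)c1 | starting material
2 | 2,4,6-trimethoxyphenyl formate (not isolated) | COc1cc(OC)c(OC=O)c(OC)c1 | intermediate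
3 | 2,4,6-trimethoxyphenol | COc1cc(OC)c(O)c(OC)c1 | intermediate
4 | 4-bromo-2,6-dimethoxyphenol | COc1cc(Br)cc(OC)c1O | starting material
5 | 2-(benzyloxy)-5-bromo-1,3-dimethoxybenzene | COc1cc(Br)cc(OC)c1OCc1ccccc1 | intermediate
6 | 2-(benzyloxy)-1,3-dimethoxy-5-(2,4,6-trimethoxyphenoxy)benzene | COc1cc(OC)c(Oc2cc(OC)c(OCc3ccccc3)c(OC)c2)c(OC)c1 | intermediate
7 | 2,6-dimethoxy-4-(2,4,6-trimethoxyphenoxy)phenol | COc1cc(OC)c(Oc2cc(OC)c(O)c(OC)c2)c(OC)c1 | intermediate
8 | trichloroethene | ClC=C(Cl)Cl | starting material
9 | dichloroacetylene (not isolated) | ClC#CCl | intermediate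
10 | 2-{[(E)-1,2-dichloroethenyl]oxy}-1,3-dimethoxy-5-(2,4,6-trimethoxyphenoxy)benzene | COc1cc(OC)c(Oc2cc(OC)c(O/C(Cl)=C\Cl)c(OC)c2)c(OC)c1 | intermediate
11 | dimethyl squarate (3,4-dimethoxycyclobut-3-ene-1,2-dione) | COC1=C(OC)C(=O)C1=O | starting material
12 | 2-[(chloroethynyl)oxy]-1,3-dimethoxy-5-(2,4,6-trimethoxyphenoxy)benzene (not isolated) | ClC#COc1c(OC)cc(Oc2c(OC)cc(OC)cc2OC)cc1OC | intermediate
13 | lithium {[2,6-dimethoxy-4-(2,4,6-trimethoxyphenoxy)phenoxy]ethynide} (not isolated) | [Li]C#COc1c(OC)cc(Oc2c(OC)cc(OC)cc2OC)cc1OC | intermediate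
14 | racemic lithium 1-{[2,6-dimethoxy-4-(2,4,6-trimethoxyphenoxy)phenoxy]ethynyl}-2,3-dimethoxy-4-oxocyclobut-2-en-1-olate (not isolated) | COC1=C(OC)C(O[Li])(C#COc2c(OC)cc(Oc3c(OC)cc(OC)cc3OC)cc2OC)C1=O | intermediate
15 | racemic 4-{[2,6-dimethoxy-4-(2,4,6-trimethoxyphenoxy)phenoxy]ethynyl}-2,3,4-trimethoxycyclobut-2-en-1-one | COC1=C(OC)C(OC)(C#COc2c(OC)cc(Oc3c(OC)cc(OC)cc3OC)cc2OC)C1=O | intermediate
16 | racemic 4-{(Z)-2-[2,6-dimethoxy-4-(2,4,6-trimethoxyphenoxy)phenoxy]ethenyl}-2,3,4-trimethoxycyclobut-2-en-1-one | COC1=C(OC)C(OC)(/C=C\Oc2c(OC)cc(Oc3c(OC)cc(OC)cc3OC)cc2OC)C1=O | intermediate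
17 | (3Z,5Z)-6-[2,6-dimethoxy-4-(2,4,6-trimethoxyphenoxy)phenoxy]-2,3,4-trimethoxyhexa-1,3,5-trien-1-one (not isolated) | O=C=C(OC)/C(OC)=C(OC)\C=C/Oc1c(OC)cc(Oc2c(OC)cc(OC)cc2OC)cc1OC | intermediate
18 | racemic 6-[2,6-dimethoxy-4-(2,4,6-trimethoxyphenoxy)phenoxy]-2,3,4-trimethoxycyclohexa-2,4-dien-1-one (not isolated) | COC1=C(OC)C(OC)=CC(Oc2c(OC)cc(Oc3c(OC)cc(OC)cc3OC)cc2OC)C1=O | intermediate
19 | 6-[2,6-dimethoxy-4-(2,4,6-trimethoxyphenoxy)phenoxy]-2,3,4-trimethoxyphenol | COc1cc(OC)c(Oc2cc(OC)c(Oc3cc(OC)c(OC)c(OC)c3O)c(OC)c2)c(OC)c1 | intermediate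
20 | (3,4,5-trimethoxyphenyl)boronic acid | COc1cc(B(O)O)cc(OC)c1OC | starting material
21 | 5-bromo-1,3-dimethoxy-2-(3,4,5-trimethoxyphenoxy)benzene | COc1cc(Br)cc(OC)c1Oc1cc(OC)c(OC)c(OC)c1 | intermediate
22 | [3,5-dimethoxy-4-(3,4,5-trimethoxyphenoxy)phenyl]lithium (not isolated) | [Li]c1cc(OC)c(Oc2cc(OC)c(OC)c(OC)c2)c(OC)c1 | intermediate
23 | lithium [3,5-dimethoxy-4-(3,4,5-trimethoxyphenoxy)phenyl]triisopropoxyborate (not isolated) | [Li+].CC(C)O[B-](OC(C)C)(OC(C)C)c1cc(OC)c(Oc2cc(OC)c(OC)c(OC)c2)c(OC)c1 | intermediate
24 | [3,5-dimethoxy-4-(3,4,5-trimethoxyphenoxy)phenyl]boronic acid | OB(O)c1cc(OC)c(Oc2cc(OC)c(OC)c(OC)c2)c(OC)c1 | intermediate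
25 | 5-bromo-2-[2,6-dimethoxy-4-(3,4,5-trimethoxyphenoxy)phenoxy]-1,3-dimethoxybenzene | COc1cc(Br)cc(OC)c1Oc1cc(OC)c(Oc2cc(OC)c(OC)c(OC)c2)c(OC)c1 | intermediate
26 | 1-[2,6-dimethoxy-4-(2,4,6-trimethoxyphenoxy)phenoxy]-2-{3,5-dimethoxy-4-[3,5-dimethoxy-4-(3,4,5-trimethoxyphenoxy)phenoxy]phenoxy}-3,4,5-trimethoxybenzene (pentadecamethyl ether of 28) | COc1cc(OC)c(Oc2cc(OC)c(Oc3cc(OC)c(OC)c(OC)c3Oc3cc(OC)c(Oc4cc(OC)c(Oc5cc(OC)c(OC)c(OC)c5)c(OC)c4)c(OC)c3)c(OC)c2)c(OC)c1 | intermediate
27 | pentadecakis(dibromoboryl) ether of 28, idealised (not isolated) | BrB(Br)Oc1cc(OB(Br)Br)c(Oc2cc(OB(Br)Br)c(Oc3cc(OB(Br)Br)c(OB(Br)Br)c(OB(Br)Br)c3Oc3cc(OB(Br)Br)c(Oc4cc(OB(Br)Br)c(Oc5cc(OB(Br)Br)c(OB(Br)Br)c(OB(Br)Br)c5)c(OB(Br)Br)c4)c(OB(Br)Br)c3)c(OB(Br)Br)c2)c(OB(Br)Br)c1 | intermediate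
28 | 4-{3,5-dihydroxy-4-[3,5-dihydroxy-4-(3,4,5-trihydroxyphenoxy)phenoxy]phenoxy}-5-[2,6-dihydroxy-4-(2,4,6-trihydroxyphenoxy)phenoxy]benzene-1,2,3-triol (CNP0270681.0) | Oc1cc(O)c(Oc2cc(O)c(Oc3cc(O)c(O)c(O)c3Oc3cc(O)c(Oc4cc(O)c(Oc5cc(O)c(O)c(O)c5)c(O)c4)c(O)c3)c(O)c2)c(O)c1 | target

## Step count and least certain steps

Total: 13 steps. Longest linear sequence: 9 steps (1, 3, 4, 5, 6, 7, 8, 12, 13, or equally 2, 3, 4, 5, 6, 7, 8, 12, 13). The DEF branch (9, 10, 11) joins at step 12.

**Step 8 (key step).** The most likely failure is interception of ketene 17 before ring closure: the inward aryloxy group may slow the electrocyclisation enough for dimerisation or for acylation of product 19 or of trace water to compete. A second risk is ionisation of the allylic enol ether of 16 on acidic surfaces before it is heated. The fallback abandons ring construction and brings ring C in preformed; it sets out from 7 and comes back at 19. Commercial 2,3,4-trimethoxyphenol would be brominated ortho to the hydroxyl (NBS, MeCN, 0 °C) to 6-bromo-2,3,4-trimethoxyphenol F1 and benzylated (BnBr, K2CO3, DMF) to 1-(benzyloxy)-6-bromo-2,3,4-trimethoxybenzene F2. Copper coupling of 7 with F2 (CuI, picolinic acid, K3PO4, DMSO, 110 °C) would give 1-(benzyloxy)-6-[2,6-dimethoxy-4-(2,4,6-trimethoxyphenoxy)phenoxy]-2,3,4-trimethoxybenzene F3, and hydrogenolysis (H2, Pd/C) would give 19.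

**Step 6.** The telescoped sequence depends on exact stoichiometry: surplus n-BuLi would add to 11, a deficit would leave 12, and methylation of the hindered tertiary alkoxide 14 may stall. The fallback separates the operations; it sets out from 10 and comes back at 15. Treatment of 10 with n-BuLi (2.2 equiv, −78 °C) and a methanol quench would give 2-(ethynyloxy)-1,3-dimethoxy-5-(2,4,6-trimethoxyphenoxy)benzene F4, isolated and used at once. Deprotonation of F4 with exactly one equivalent of n-BuLi would give 13 free of excess base. Addition to 11 and an NH4Cl quench would give racemic 4-{[2,6-dimethoxy-4-(2,4,6-trimethoxyphenoxy)phenoxy]ethynyl}-4-hydroxy-2,3-dimethoxycyclobut-2-en-1-one F5, which would be methylated under neutral conditions (MeI, Ag2O, MeCN) to 15.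

**Step 7.** The most likely failure is over-reduction of the electron-rich enol ether or stalling of the poisoned catalyst, together with acid-catalysed loss of the enol ether on work-up. The fallback fixes the alkene geometry by hydrometalation before the C–C bond is made and passes through the E series; it sets out from 10 (through F4, made as under step 6) and comes back at 19.
- Cp2Zr(H)Cl (THF, rt) would add syn to F4 to give chlorobis(cyclopentadienyl){(E)-2-[2,6-dimethoxy-4-(2,4,6-trimethoxyphenoxy)phenoxy]ethenyl}zirconium F6.
- Iodine would convert F6 into 2-{[(E)-2-iodoethenyl]oxy}-1,3-dimethoxy-5-(2,4,6-trimethoxyphenoxy)benzene F7.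
- Iodine–lithium exchange (t-BuLi, 2 equiv, THF/Et2O/pentane, −100 °C) would give {(E)-2-[2,6-dimethoxy-4-(2,4,6-trimethoxyphenoxy)phenoxy]ethenyl}lithium F8.
- Immediate transfer of F8 onto 11 would give the racemic lithium alkoxide F9.
- MeOTf would give racemic 4-{(E)-2-[2,6-dimethoxy-4-(2,4,6-trimethoxyphenoxy)phenoxy]ethenyl}-2,3,4-trimethoxycyclobut-2-en-1-one F10.
- Heating F10 as in step 8 would pass through the (3Z,5E)-dienylketene F11 and 18 to 19.

F8 must not be warmed, because anti elimination of lithium aryloxide is its decomposition path; that is why this sequence is the fallback and not the main line.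

**Step 11.** With a di-ortho-methoxy phenol the copper-bound aryl may be lost by protodeboronation or homocoupling of 24 faster than the C–O bond forms. The fallback changes from oxidative boron coupling to a halide-selective Ullmann coupling; it sets out from 21 and comes back at 25. Bromine–lithium exchange of 21 to 22 and an iodine quench would give 5-iodo-1,3-dimethoxy-2-(3,4,5-trimethoxyphenoxy)benzene F12. Coupling of F12 with 4 (CuI, picolinic acid, K3PO4, DMSO, 80 °C) would give 25; the iodide reacts first because the ring of 4 is deactivated towards copper insertion by its own para-phenoxide.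

**Step 12.** C–O bond formation may be too slow at a phenoxide with two ortho substituents, one of them the bulky ring B ether, so hydrodebromination of 25 and oxidation of 19 would take over. The fallback attaches ring D by nucleophilic aromatic substitution and moves the copper coupling to a less hindered phenol; it sets out from 19 and comes back at 26.
- 19 and commercial 4-fluoro-2,6-dimethoxybenzaldehyde (Cs2CO3, DMF, 100 °C) would give 4-{6-[2,6-dimethoxy-4-(2,4,6-trimethoxyphenoxy)phenoxy]-2,3,4-trimethoxyphenoxy}-2,6-dimethoxybenzaldehyde F13.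
- Baeyer–Villiger oxidation (mCPBA) would give the corresponding aryl formate F14.
- Methanolysis (K2CO3, MeOH) would give 4-{6-[2,6-dimethoxy-4-(2,4,6-trimethoxyphenoxy)phenoxy]-2,3,4-trimethoxyphenoxy}-2,6-dimethoxyphenol F15.
- Coupling of F15 with 21 under the conditions of step 3 would give 26.

**Step 13.** Dealkylation may stop short at some of the fifteen sites, and the free polyphenol may be degraded by oxidation during isolation. The fallback isolates the product as a stable derivative; it sets out from 26 and comes back at 28. After BBr3 treatment and quench, the crude product would be acetylated (Ac2O, pyridine, DMAP) to the pentadecaacetate of 28 F16, which can be chromatographed away from partly methylated material. Acid transesterification (HCl in degassed MeOH, generated from AcCl, rt) would then release 28 without ever forming a phenoxide.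

## Further compounds

F1 | step 8 | 6-bromo-2,3,4-trimethoxyphenol | COc1cc(Br)c(O)c(OC)c1OC
F2 | step 8 | 1-(benzyloxy)-6-bromo-2,3,4-trimethoxybenzene | COc1cc(Br)c(OCc2ccccc2)c(OC)c1OC
F3 | step 8 | 1-(benzyloxy)-6-[2,6-dimethoxy-4-(2,4,6-trimethoxyphenoxy)phenoxy]-2,3,4-trimethoxybenzene | COc1cc(OC)c(Oc2cc(OC)c(Oc3cc(OC)c(OC)c(OC)c3OCc3ccccc3)c(OC)c2)c(OC)c1
F4 | step 6 | 2-(ethynyloxy)-1,3-dimethoxy-5-(2,4,6-trimethoxyphenoxy)benzene | C#COc1c(OC)cc(Oc2c(OC)cc(OC)cc2OC)cc1OC
F5 | step 6 | racemic 4-{[2,6-dimethoxy-4-(2,4,6-trimethoxyphenoxy)phenoxy]ethynyl}-4-hydroxy-2,3-dimethoxycyclobut-2-en-1-one | COC1=C(OC)C(O)(C#COc2c(OC)cc(Oc3c(OC)cc(OC)cc3OC)cc2OC)C1=O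
F6 | step 7 | chlorobis(cyclopentadienyl){(E)-2-[2,6-dimethoxy-4-(2,4,6-trimethoxyphenoxy)phenoxy]ethenyl}zirconium | Cl[Zr](/C=C/Oc1c(OC)cc(Oc2c(OC)cc(OC)cc2OC)cc1OC)(C1C=CC=C1)C1C=CC=C1
F7 | step 7 | 2-{[(E)-2-iodoethenyl]oxy}-1,3-dimethoxy-5-(2,4,6-trimethoxyphenoxy)benzene | I/C=C/Oc1c(OC)cc(Oc2c(OC)cc(OC)cc2OC)cc1OC
F8 | step 7 | {(E)-2-[2,6-dimethoxy-4-(2,4,6-trimethoxyphenoxy)phenoxy]ethenyl}lithium | [Li]/C=C/Oc1c(OC)cc(Oc2c(OC)cc(OC)cc2OC)cc1OC
F9 | step 7 | racemic lithium 1-{(E)-2-[2,6-dimethoxy-4-(2,4,6-trimethoxyphenoxy)phenoxy]ethenyl}-2,3-dimethoxy-4-oxocyclobut-2-en-1-olate | COC1=C(OC)C(O[Li])(/C=C/Oc2c(OC)cc(Oc3c(OC)cc(OC)cc3OC)cc2OC)C1=O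
F10 | step 7 | racemic 4-{(E)-2-[2,6-dimethoxy-4-(2,4,6-trimethoxyphenoxy)phenoxy]ethenyl}-2,3,4-trimethoxycyclobut-2-en-1-one | COC1=C(OC)C(OC)(/C=C/Oc2c(OC)cc(Oc3c(OC)cc(OC)cc3OC)cc2OC)C1=O
F11 | step 7 | (3Z,5E)-6-[2,6-dimethoxy-4-(2,4,6-trimethoxyphenoxy)phenoxy]-2,3,4-trimethoxyhexa-1,3,5-trien-1-one | O=C=C(OC)/C(OC)=C(OC)\C=C\Oc1c(OC)cc(Oc2c(OC)cc(OC)cc2OC)cc1OC
F12 | step 11 | 5-iodo-1,3-dimethoxy-2-(3,4,5-trimethoxyphenoxy)benzene | COc1cc(I)cc(OC)c1Oc1cc(OC)c(OC)c(OC)c1
F13 | step 12 | 4-{6-[2,6-dimethoxy-4-(2,4,6-trimethoxyphenoxy)phenoxy]-2,3,4-trimethoxyphenoxy}-2,6-dimethoxybenzaldehyde | COc1cc(OC)c(Oc2cc(OC)c(Oc3cc(OC)c(OC)c(OC)c3Oc3cc(OC)c(C=O)c(OC)c3)c(OC)c2)c(OC)c1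
F14 | step 12 | 4-{6-[2,6-dimethoxy-4-(2,4,6-trimethoxyphenoxy)phenoxy]-2,3,4-trimethoxyphenoxy}-2,6-dimethoxyphenyl formate | COc1cc(OC)c(Oc2cc(OC)c(Oc3cc(OC)c(OC)c(OC)c3Oc3cc(OC)c(OC=O)c(OC)c3)c(OC)c2)c(OC)c1
F15 | step 12 | 4-{6-[2,6-dimethoxy-4-(2,4,6-trimethoxyphenoxy)phenoxy]-2,3,4-trimethoxyphenoxy}-2,6-dimethoxyphenol | COc1cc(OC)c(Oc2cc(OC)c(Oc3cc(OC)c(OC)c(OC)c3Oc3cc(OC)c(O)c(OC)c3)c(OC)c2)c(OC)c1
F16 | step 13 | pentadecaacetate of 28 | CC(=O)Oc1cc(OC(C)=O)c(Oc2cc(OC(C)=O)c(Oc3cc(OC(C)=O)c(OC(C)=O)c(OC(C)=O)c3Oc3cc(OC(C)=O)c(Oc4cc(OC(C)=O)c(Oc5cc(OC(C)=O)c(OC(C)=O)c(OC(C)=O)c5)c(OC(C)=O)c4)c(OC(C)=O)c3)c(OC(C)=O)c2)c(OC(C)=O)c1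
A1 | alternative 1 | (cyclopentadienyl)(η6-2,5-dichloro-1,3-dimethoxybenzene)ruthenium hexafluorophosphate, written as components | COc1cc(Cl)cc(OC)c1Cl.[Ru+2].[cH-]1cccc1.F[P-](F)(F)(F)(F)F
A2 | alternative 1 | 2-(benzyloxy)-3,4,5-trimethoxyphenol | COc1cc(O)c(OCc2ccccc2)c(OC)c1OC
A3 | alternative 1 | cyclopentadienylruthenium hexafluorophosphate complex of the ABC trimer benzyl ether (metal on ring B), written as components | COc1cc(OC)c(Oc2cc(OC)c(Oc3cc(OC)c(OC)c(OC)c3OCc3ccccc3)c(OC)c2)c(OC)c1.[Ru+2].[cH-]1cccc1.F[P-](F)(F)(F)(F)F
A4 | alternative 2 | 2-[2-(benzyloxy)-3,4,5-trimethoxyphenoxy]-1-methoxy-1,3-bis(trimethylsilyloxy)buta-1,3-diene (ketene acetal geometry not defined) | C=C(O[Si](C)(C)C)C(Oc1cc(OC)c(OC)c(OC)c1OCc1ccccc1)=C(OC)O[Si](C)(C)C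
A5 | alternative 2 | methyl 3-(2,4,6-trimethoxyphenoxy)prop-2-ynoate | COC(=O)C#COc1c(OC)cc(OC)cc1OC
A6 | alternative 2 | methyl 3-[2-(benzyloxy)-3,4,5-trimethoxyphenoxy]-2,4-dihydroxy-6-(2,4,6-trimethoxyphenoxy)benzoate | COC(=O)c1c(O)c(Oc2cc(OC)c(OC)c(OC)c2OCc2ccccc2)c(O)cc1Oc1c(OC)cc(OC)cc1OC
A7 | alternative 3 | dimethyl 3-oxopentanedioate | COC(=O)CC(=O)CC(=O)OC
A8 | alternative 3 | dimethyl 2-(BCDEF-oxy)propanedioate, the aryl group being the permethylated pentamer attached through ring B C1 | COC(=O)C(Oc1cc(OC)c(Oc2cc(OC)c(OC)c(OC)c2Oc2cc(OC)c(Oc3cc(OC)c(Oc4cc(OC)c(OC)c(OC)c4)c(OC)c3)c(OC)c2)c(OC)c1)C(=O)OC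
A9 | alternative 3 | dimethyl 2,4,6-trihydroxy-5-(BCDEF-oxy)benzene-1,3-dicarboxylate | COC(=O)c1c(O)c(C(=O)OC)c(O)c(Oc2cc(OC)c(Oc3cc(OC)c(OC)c(OC)c3Oc3cc(OC)c(Oc4cc(OC)c(Oc5cc(OC)c(OC)c(OC)c5)c(OC)c4)c(OC)c3)c(OC)c2)c1O
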